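The target is numbered as a biflavanone: O1, C2, C3, C4, C4a, C5–C8, C8a in the first unit, double-primed locants in the second.

- Retrosynthesis: after removal of two benzyl ethers from O7 and O7'', both halves of the C2-symmetric target are cut at once at the aryl ether bonds O1–C8a and O1''–C8a'' and at C2–C3 and C2''–C3''. This leaves two molecules of 4-methoxybenzaldehyde and one symmetric 1,4-bis(2-fluoroaryl)butane-1,4-dione, used as its bis(silyl enol ether).
- The diketone is cut at both aryl–acyl bonds into two molecules of an arylmagnesium reagent (from 4-bromo-3,5-difluorophenol) and the bis(Weinreb amide) of succinic acid. Each C5 methoxy group comes from SNAr on a 2,6-difluoroaryl ketone.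
- Forward order: ring A is bought, two ring A units are joined through the chain C4–C3–C3''–C4'', and both ends are elaborated in parallel (two-directional). The two pyranone rings (rings C) then close together in one operation that joins three components, and debenzylation ends the route.
- Enabling feature: in each half the C4 carbonyl makes C3 an enolate carbon and at the same time turns ring A carbon C8a, ortho to it and bearing fluorine, into an SNAr acceptor (vinylogous acyl fluoride C8a=C4a–C4=O) placed for a six-membered closure by the aldolate oxygen. The C2 axis through the C3–C3'' bond lets one event serve both halves.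
- Stereochemistry: C2 and C2'' are set in the ring-closing SNAr by a chiral ammonium counter-cation acting on equilibrating aldolates. C3 and C3'' settle by epimerisation to the 2,3-trans arrangement.

Key step: step 6

Whichever pseudoenantiomer of the cinchona cation favours closure of the (S)-configured aldolates is to be used in step 6.

Step 1
Reactants: 1 4-bromo-3,5-difluorophenol
Product: 2 5-(benzyloxy)-2-bromo-1,3-difluorobenzene
Conditions: BnBr (1.1 equiv), K2CO3 (1.5 equiv), DMF, rt
Reagents that add atoms: benzyl bromide, BrCc1ccccc1
Why: Williamson ether synthesis: the acidic difluorophenol is O-alkylated cleanly by the benzylic bromide, and the benzyl ether is inert to every later step until the final hydrogenolysis; no stereocenter is formed.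

Step 2
Reactants: 3 succinyl chloride; 4 N,O-dimethylhydroxylamine hydrochloride
Product: 5 N1,N4-dimethoxy-N1,N4-dimethylbutanediamide
Conditions: 4 (2.2 equiv), pyridine (4.5 equiv), CH2Cl2, 0 °C → rt
Reagents that add atoms: none
Why: Amide formation: each of the two acid chloride groups of 3 acylates the nitrogen of one molecule of 4, so two equivalents of 4 are consumed per molecule of 3, and the resulting bis(Weinreb amide) delivers the four-carbon chain at the ketone oxidation level; no stereocenter is formed.

Step 3
Reactants: 2 5-(benzyloxy)-2-bromo-1,3-difluorobenzene; 5 N1,N4-dimethoxy-N1,N4-dimethylbutanediamide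
Product: 7 1,4-bis[4-(benzyloxy)-2,6-difluorophenyl]butane-1,4-dione, via arylmagnesium chloride 6 (not isolated)
Conditions: 2 (2.2 equiv), iPrMgCl·LiCl (2.3 equiv), THF, −20 °C; then 5 (1.0 equiv), −20 °C → rt; 1 M aq HCl
Reagents that add atoms: none
Why: Bromine–magnesium exchange is fast at the carbon flanked by two fluorines, and two molecules of arylmagnesium 6 are taken up per molecule of 5, one at each amide, because the chelated tetrahedral adducts persist until the acidic work-up (twofold Weinreb ketone synthesis); the low temperature holds back loss of metal fluoride to an aryne, and no stereocenter is formed.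

Step 4
Reactants: 7 1,4-bis[4-(benzyloxy)-2,6-difluorophenyl]butane-1,4-dione
Product: 8 1,4-bis[4-(benzyloxy)-2-fluoro-6-methoxyphenyl]butane-1,4-dione
Conditions: NaOMe (2.1 equiv), THF/MeOH, 0 °C → 40 °C
Reagents that add atoms: sodium methoxide, [Na+].[O-]C
Why: SNAr at a fluorine ortho to the ketone: on each ring the first methoxy group donates into the carbonyl and so retards a second substitution, which should stop the reaction at one methoxy and one fluorine per ring; no stereocenter is formed.

Step 5
Reactants: 8 1,4-bis[4-(benzyloxy)-2-fluoro-6-methoxyphenyl]butane-1,4-dione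
Product: 9 (1Z,3Z)-1,4-bis[4-(benzyloxy)-2-fluoro-6-methoxyphenyl]-1,4-bis[(trimethylsilyl)oxy]buta-1,3-diene
Conditions: Me3SiOTf (2.4 equiv), Et3N (3 equiv), CH2Cl2, 0 °C; pentane extraction without aqueous acid
Reagents that add atoms: trimethylsilyl trifluoromethanesulfonate, C[Si](C)(C)OS(=O)(=O)C(F)(F)F
Why: Soft enolisation with a silyl triflate and a tertiary amine (silyl enol ether formation) converts both ketones into the conjugated bis(silyl enol ether), expected as the (1Z,3Z) isomer, whose geometry has no bearing on the outcome of step 6; no stereocenter is formed.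

Step 6
Reactants: 9 (1Z,3Z)-1,4-bis[4-(benzyloxy)-2-fluoro-6-methoxyphenyl]-1,4-bis[(trimethylsilyl)oxy]buta-1,3-diene; 10 4-methoxybenzaldehyde
Product: 14 (2S,2''S,3R,3''R)-7,7''-bis(benzyloxy)-5,5''-dimethoxy-2,2''-bis(4-methoxyphenyl)-3,3''-bichroman-4,4''-dione, via first aldolate 11 (not isolated), via half-closed enol ether 12 (not isolated), via second aldolate 13 (not isolated)
Conditions: 10 (2.2 equiv), O-allyl-N-(9-anthracenylmethyl)cinchonidinium or -cinchoninium bifluoride (10 mol%, whichever leads to the 2S,2''S series), 4 Å molecular sieves, toluene/CH2Cl2, −40 °C → 0 °C; AcOH quench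
Reagents that add atoms: none
Why: Proposed new method: fluoride from the catalyst desilylates one enol ether of 9, the ammonium enolate adds reversibly to 10 (the aldol addition of silyl enol ethers under chiral quaternary ammonium fluoride catalysis, a Mukaiyama-type aldol, is the closest known reaction), and the aldolate oxygen of 11 attacks the fluorine-bearing ring A carbon C8a, activated as a vinylogous acyl fluoride (C8a=C4a–C4=O) with both alkoxy groups meta to the reacting carbon where they do not destabilise the anionic σ-adduct; loss of fluoride closes the pyranone ring and returns exactly the fluoride needed to desilylate the next enol ether, so that Me3SiF is the only by-product and no external base is present (fluoride-catalysed SNAr of silyl ethers on aryl fluorides and asymmetric phase-transfer SNAr are the other close precedents). Each of the two pyranone rings closes in a six-membered addition–elimination mode, 6-endo-trig with respect to the C8a=C4a–C4=O acceptor and exo with respect to the departing C–F bond, through a chair-like transition state with the 4-methoxyphenyl group equatorial. C2 and C2'' are set in this irreversible closure: the aldolates are expected to interconvert by retro-aldol faster than they cyclise, so the chosen chiral cation paired with the anionic σ-adduct should select the (S)-configured aldolate at each end (dynamic kinetic resolution), and because the selection operates twice, a wrong-sense closure is diverted mainly into the separable meso diastereomer, which raises the enantiomeric purity of the C2-symmetric product. C3 and C3'' lie α to the ketones and should epimerise in the mildly basic fluoride medium to the 2,3-trans, diequatorial arrangement in both rings, which with (2S,2''S) fixed is the (3R,3''R) configuration of the target. The step needs O-arylation to beat C-arylation by the distal enolate, silanolate elimination to a benzylidene ketone and aldol–Tishchenko hydride transfer; this is to be secured by the ortho placement of fluorine and acyl group on ring A, by the distal carbonyl staying masked as its silyl enol ether until the first ring has closed, by the reversibility of every event before closure, by the near-stoichiometric charge of 10, and by the single fluorine left on each ring after step 4.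

Step 7
Reactants: 14 (2S,2''S,3R,3''R)-7,7''-bis(benzyloxy)-5,5''-dimethoxy-2,2''-bis(4-methoxyphenyl)-3,3''-bichroman-4,4''-dione
Product: 15 4',4''',5,5''-tetramethylchamaejasmin
Conditions: H2 (1 atm), 10% Pd/C, EtOAc/MeOH, rt
Reagents that add atoms: none
Why: Catalytic hydrogenolysis cleaves the two primary benzyl aryl ethers faster than the hindered secondary C2–O1 bonds of the pyranone rings and does so under neutral conditions, which avoids the base-induced ring opening and C2 epimerisation of flavanones and leaves all four stereocenters and the methyl ethers untouched.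

Compound list
1 | 4-bromo-3,5-difluorophenol | Oc1cc(F)c(Br)c(F)c1 | starting material
2 | 5-(benzyloxy)-2-bromo-1,3-difluorobenzene | Fc1cc(OCc2ccccc2)cc(F)c1Br | intermediate
3 | succinyl chloride | O=C(Cl)CCC(=O)Cl | starting material
4 | N,O-dimethylhydroxylamine hydrochloride | CNOC.Cl | starting material
5 | N1,N4-dimethoxy-N1,N4-dimethylbutanediamide | CON(C)C(=O)CCC(=O)N(C)OC | intermediate
6 | [4-(benzyloxy)-2,6-difluorophenyl]magnesium chloride (LiCl complex, not isolated) | Fc1cc(OCc2ccccc2)cc(F)c1[Mg]Cl | intermediate
7 | 1,4-bis[4-(benzyloxy)-2,6-difluorophenyl]butane-1,4-dione | O=C(CCC(=O)c1c(F)cc(OCc2ccccc2)cc1F)c1c(F)cc(OCc2ccccc2)cc1F | intermediate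
8 | 1,4-bis[4-(benzyloxy)-2-fluoro-6-methoxyphenyl]butane-1,4-dione | O=C(CCC(=O)c1c(F)cc(OCc2ccccc2)cc1OC)c1c(F)cc(OCc2ccccc2)cc1OC | intermediate
9 | (1Z,3Z)-1,4-bis[4-(benzyloxy)-2-fluoro-6-methoxyphenyl]-1,4-bis[(trimethylsilyl)oxy]buta-1,3-diene | C[Si](C)(C)O/C(=C\C=C(/O[Si](C)(C)C)c1c(F)cc(OCc2ccccc2)cc1OC)c1c(F)cc(OCc2ccccc2)cc1OC | intermediate
10 | 4-methoxybenzaldehyde | COc1ccc(C=O)cc1 | starting material
11 | (1S,3Z)-2-[4-(benzyloxy)-2-fluoro-6-methoxybenzoyl]-4-[4-(benzyloxy)-2-fluoro-6-methoxyphenyl]-1-(4-methoxyphenyl)-4-[(trimethylsilyl)oxy]but-3-en-1-olate (anion of the ammonium ion pair, epimers at chain C2, not isolated) | COc1ccc([C@@H]([O-])C(C(=O)c2c(F)cc(OCc3ccccc3)cc2OC)/C=C(\O[Si](C)(C)C)c2c(F)cc(OCc3ccccc3)cc2OC)cc1 | intermediate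
12 | (2S,3R)-7-(benzyloxy)-3-{(Z)-2-[4-(benzyloxy)-2-fluoro-6-methoxyphenyl]-2-[(trimethylsilyl)oxy]ethenyl}-5-methoxy-2-(4-methoxyphenyl)chroman-4-one (not isolated) | COc1ccc([C@H]2Oc3cc(OCc4ccccc4)cc(OC)c3C(=O)[C@@H]2/C=C(\O[Si](C)(C)C)c2c(F)cc(OCc3ccccc3)cc2OC)cc1 | intermediate
13 | (1S)-3-[4-(benzyloxy)-2-fluoro-6-methoxyphenyl]-2-[(2S,3R)-7-(benzyloxy)-5-methoxy-2-(4-methoxyphenyl)-4-oxochroman-3-yl]-1-(4-methoxyphenyl)-3-oxopropan-1-olate (anion of the ammonium ion pair, epimers at chain C2, not isolated) | COc1ccc([C@H]2Oc3cc(OCc4ccccc4)cc(OC)c3C(=O)[C@@H]2C([C@H]([O-])c2ccc(OC)cc2)C(=O)c2c(F)cc(OCc3ccccc3)cc2OC)cc1 | intermediate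
14 | (2S,2''S,3R,3''R)-7,7''-bis(benzyloxy)-5,5''-dimethoxy-2,2''-bis(4-methoxyphenyl)-3,3''-bichroman-4,4''-dione | COc1ccc([C@H]2Oc3cc(OCc4ccccc4)cc(OC)c3C(=O)[C@@H]2[C@H]2C(=O)c3c(OC)cc(OCc4ccccc4)cc3O[C@@H]2c2ccc(OC)cc2)cc1 | intermediate
15 | 4',4''',5,5''-tetramethylchamaejasmin, (2S,2''S,3R,3''R)-7,7''-dihydroxy-5,5''-dimethoxy-2,2''-bis(4-methoxyphenyl)-3,3''-bichroman-4,4''-dione | COc1ccc([C@H]2Oc3cc(O)cc(OC)c3C(=O)[C@@H]2[C@H]2C(=O)c3c(OC)cc(O)cc3O[C@@H]2c2ccc(OC)cc2)cc1 | target

Total step count: 7. Longest linear sequence: 6 steps (steps 1, 3, 4, 5, 6 and 7 from compound 1; step 2 is a side branch).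

Steps most likely to fail

Step 6 (proposed new method). The chiral cation may discriminate too weakly between the equilibrating aldolates at the ring-closing stage, which would raise the share of meso and racemic material. The closure may also be outrun by silanolate elimination or by hydride transfer to excess aldehyde. The fallback uses known chemistry only, sets out from 8 and returns at 14. The dilithium bis-enolate of 8 (LiN(SiMe3)2, 2.2 equiv, THF, −78 °C) is added to 10 (2.2 equiv) and quenched cold with AcOH to give the bis-aldol 1,4-bis[4-(benzyloxy)-2-fluoro-6-methoxyphenyl]-2,3-bis[hydroxy(4-methoxyphenyl)methyl]butane-1,4-dione F1 as a diastereomer mixture. NaH (2.2 equiv) in THF/DMF (0 °C → rt) should then close both rings by conventional intramolecular SNAr of the alkoxides. Because every stereocenter equilibrates under these conditions, the all-trans products are expected without absolute control: 14 together with its (2R,2''R,3S,3''S) enantiomer F2 and the (2S,3R,2''R,3''S) meso diastereomer F3. F3 is removed by chromatography or crystallisation and F2 by preparative chromatography on a chiral stationary phase (amylose tris(3,5-dimethylphenylcarbamate)), which returns the route to 14.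

Step 4. The two rings react independently, so under- and over-substitution across the molecule may give a statistical mixture that is hard to separate at the dimer stage. The fallback sets out from 2 and returns at 8, bypassing 5 and 7. Bromine–magnesium exchange on 2 (iPrMgCl·LiCl) and acylation with N-methoxy-N-methylacetamide should give 1-[4-(benzyloxy)-2,6-difluorophenyl]ethan-1-one F4. NaOMe (1.05 equiv) then has a single ring to address and should give 1-[4-(benzyloxy)-2-fluoro-6-methoxyphenyl]ethan-1-one F5, which can be purified as a monomer. Oxidative homocoupling of two molecules of its lithium enolate (LiN(iPr)2, THF, −78 °C; then CuCl2, DMF) joins C3 to C3'' and gives 8.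

Step 5. Acid-promoted cyclodehydration of the 1,4-diketone to a furan (Paal–Knorr) under the silyl triflate, or hydrolytic loss of the trimethylsilyl groups on isolation, may prevent clean access to the bis(enol ether). The fallback sets out from 8 and returns at 14. It changes both the mode of enolisation and the helper group: the dipotassium bis-enolate (KN(SiMe3)2, 2.2 equiv, THF, −78 °C) is trapped with tert-butyldimethylsilyl chloride (2.4 equiv) to give the chromatographically robust (1Z,3Z)-1,4-bis[4-(benzyloxy)-2-fluoro-6-methoxyphenyl]-1,4-bis[(tert-butyldimethylsilyl)oxy]buta-1,3-diene F6. F6 is then submitted to the conditions of step 6 and should give 14 by the same fluoride relay.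

Further compounds
F1 | step 6 | 1,4-bis[4-(benzyloxy)-2-fluoro-6-methoxyphenyl]-2,3-bis[hydroxy(4-methoxyphenyl)methyl]butane-1,4-dione (diastereomer mixture) | COc1ccc(C(O)C(C(=O)c2c(F)cc(OCc3ccccc3)cc2OC)C(C(O)c2ccc(OC)cc2)C(=O)c2c(F)cc(OCc3ccccc3)cc2OC)cc1
F2 | step 6 | (2R,2''R,3S,3''S)-7,7''-bis(benzyloxy)-5,5''-dimethoxy-2,2''-bis(4-methoxyphenyl)-3,3''-bichroman-4,4''-dione (enantiomer of 14) | COc1ccc([C@@H]2Oc3cc(OCc4ccccc4)cc(OC)c3C(=O)[C@H]2[C@@H]2C(=O)c3c(OC)cc(OCc4ccccc4)cc3O[C@H]2c2ccc(OC)cc2)cc1
F3 | step 6 | (2S,3R,2''R,3''S)-7,7''-bis(benzyloxy)-5,5''-dimethoxy-2,2''-bis(4-methoxyphenyl)-3,3''-bichroman-4,4''-dione (meso diastereomer of 14) | COc1ccc([C@H]2Oc3cc(OCc4ccccc4)cc(OC)c3C(=O)[C@@H]2[C@@H]2C(=O)c3c(OC)cc(OCc4ccccc4)cc3O[C@H]2c2ccc(OC)cc2)cc1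
F4 | step 4 | 1-[4-(benzyloxy)-2,6-difluorophenyl]ethan-1-one | CC(=O)c1c(F)cc(OCc2ccccc2)cc1F
F5 | step 4 | 1-[4-(benzyloxy)-2-fluoro-6-methoxyphenyl]ethan-1-one | CC(=O)c1c(F)cc(OCc2ccccc2)cc1OC
F6 | step 5 | (1Z,3Z)-1,4-bis[4-(benzyloxy)-2-fluoro-6-methoxyphenyl]-1,4-bis[(tert-butyldimethylsilyl)oxy]buta-1,3-diene | CC(C)(C)[Si](C)(C)O/C(=C\C=C(/O[Si](C)(C)C(C)(C)C)c1c(F)cc(OCc2ccccc2)cc1OC)c1c(F)cc(OCc2ccccc2)cc1OC
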